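Eremophilane numbering is used throughout (C3 ester carbinol, C4 and C5 methyl-bearing, C10 ring-fusion sp2 carbon, C9 enol, C8 ketone, C7 isopropylidene-bearing, C6 methylene). Ring A hides a furan: C10, C1, C2, C3 and the C3 oxygen. An intramolecular Diels–Alder reaction of this furan with a tigloyl ketone, tethered through C9–C6 (future ring B), forms C10–C5 and C3–C4 in one operation, closes rings A and B and sets C3, C4 and C5. Opening the oxygen bridge later gives the C3 hydroxyl and the C9=C10 enol bond. The precursor is an acyclic furyl carbinol silyl ether with a dithiane-masked C8 ketone; its C9 stereocentre steers the facial sense and is erased afterwards.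

Key step: step 6

Remark: the enantiomer of 5 that is carried forward is chosen on the model that the tether adopts a chair in step 6 with the C9 silyloxy group equatorial.

Step 1
Reactants: 1 furfural; 2 ethynylmagnesium bromide
Product: 4 rac-1-(furan-2-yl)prop-2-yn-1-yl acetate, via bromomagnesium 1-(furan-2-yl)prop-2-yn-1-olate 3 (not isolated)
Conditions: THF, 0 °C; then Ac2O, 0 °C to rt
Reagents that add atoms: acetic anhydride, CC(=O)OC(C)=O
Why: Grignard 1,2-addition of the acetylide to the aldehyde followed by acylation of the magnesium alkoxide in the same flask gives the propargylic acetate, whose carbinol centre is formed racemic and is resolved in step 2.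

Step 2
Reactants: 4 rac-1-(furan-2-yl)prop-2-yn-1-yl acetate
Product: 5 (R)-1-(furan-2-yl)prop-2-yn-1-ol
Conditions: immobilised Candida antarctica lipase B, phosphate buffer pH 7/acetone, 30 °C, stopped near half conversion; chromatography
Reagents that add atoms: none
Why: Lipase-catalysed enantioselective ester hydrolysis (kinetic resolution) should release the (R)-alcohol, because lipase B accepts the secondary ester that places the small ethynyl group in its medium pocket and the furyl ring in its large pocket, and the unreacted (S)-acetate is removed by chromatography.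

Step 3
Reactants: 5 (R)-1-(furan-2-yl)prop-2-yn-1-ol
Product: 6 (R)-2-[1-(triisopropylsilyloxy)prop-2-yn-1-yl]furan
Conditions: i-Pr3SiOTf, 2,6-lutidine, CH2Cl2, 0 °C
Reagents that add atoms: triisopropylsilyl trifluoromethanesulfonate, CC(C)[Si](C(C)C)(C(C)C)OS(=O)(=O)C(F)(F)F
Why: Silylation of the secondary alcohol with the silyl triflate and a hindered pyridine base leaves the stereocentre untouched, and the bulky, weakly Lewis-basic silyl ether later suppresses ionisation at the furylic carbon under the Lewis acid of step 6.

Step 4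
Reactants: 6 (R)-2-[1-(triisopropylsilyloxy)prop-2-yn-1-yl]furan; 7 tigloyl chloride, (E)-2-methylbut-2-enoyl chloride
Product: 8 (R,E)-1-(furan-2-yl)-5-methyl-1-(triisopropylsilyloxy)hept-5-en-2-yn-4-one
Conditions: PdCl2(PPh3)2 (2 mol %), CuI (4 mol %), Et3N, THF, rt
Reagents that add atoms: none
Why: Acyl Sonogashira coupling of the terminal alkyne with the acid chloride gives the ynone under mild amine base, with the E geometry of the tigloyl unit carried over from 7 and the carbinol centre untouched.

Step 5
Reactants: 8 (R,E)-1-(furan-2-yl)-5-methyl-1-(triisopropylsilyloxy)hept-5-en-2-yn-4-one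
Product: 10 (S,E)-1-{2-[(furan-2-yl)(triisopropylsilyloxy)methyl]-1,3-dithian-2-yl}-3-methylpent-3-en-2-one, via mono-thiol adduct 9 (not isolated)
Conditions: HS(CH2)3SH (1.1 equiv), NaOMe (0.3 equiv), MeOH/CH2Cl2, −10 °C to rt
Reagents that add atoms: propane-1,3-dithiol, SCCCS
Why: Base-catalysed double thia-Michael addition of the dithiol to the ynone (first intermolecular, then 6-exo intramolecular at the same carbon) masks the future C8 ketone as an sp3 dithiane and leaves the far less electrophilic trisubstituted tigloyl enone intact; the carbinol centre is unchanged and its descriptor becomes S only through the priority change.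

Step 6
Reactants: 10 (S,E)-1-{2-[(furan-2-yl)(triisopropylsilyloxy)methyl]-1,3-dithian-2-yl}-3-methylpent-3-en-2-one
Product: 11 (3R,4R,5R,9S,10S)-3,10-epoxy-bridged cycloadduct: octalin skeleton with C1=C2, C6 ketone, C8 spiro-1,3-dithiane, 9-triisopropylsilyloxy and 4,5-dimethyl groups
Conditions: MeAlCl2 (1.5 equiv), CH2Cl2, −78 °C; cold aqueous potassium sodium tartrate; used at once in step 7
Reagents that add atoms: none
Why: MeAlCl2 complexes the tigloyl ketone and the furan adds across the C4=C5 bond in a concerted, asynchronous intramolecular [4+2] cycloaddition (furan C2 and C5 are the diene termini C10 and C3), the closest known type being the alkylaluminium-chloride-promoted intramolecular Diels–Alder reaction of furans that carry an enone on a four-atom side chain at low temperature. Ring A is closed as the cyclohexene of a 7-oxanorbornene by the cycloaddition itself, and ring B as a six-membered ring in the fused mode through the tether C9–C8–C7–C6, which can only span C10 and the exo position of C5 (tether syn to the oxygen bridge). Suprafacial addition to the E-alkene makes the C4 and C5 methyl groups cis, and the exo tether places both of them endo, that is anti to the bridging oxygen that becomes the C3–O bond, so C3, C4 and C5 emerge with the relative configuration of the target (C10 is a bridgehead and is later made sp2). The absolute sense is set by C9: in the chair-like tether the silyloxy group is equatorial on one furan face and would be syn-axial to the C5 methyl on the other, so the (9S) centre should select the (3R,4R,5R) series. The step needs facial selectivity and a favourable position of the cycloaddition equilibrium; the first rests on the C9 substituent, the second on the low temperature, the Lewis acid and the geminally disubstituted dithiane carbon in the tether, and the adduct is reduced at once so that it cannot revert.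

Step 7
Reactants: 11 cycloadduct
Product: 12 (3R,4R,5R,9S,10S)-1,2-dihydro cycloadduct: saturated 3,10-epoxy tricycle with C6 ketone, C8 spiro-1,3-dithiane and 9-triisopropylsilyloxy group
Conditions: 2-nitrobenzenesulfonohydrazide, Et3N, CH2Cl2, 0 °C to rt
Reagents that add atoms: none
Why: Diimide transfer hydrogenation reduces the strained disubstituted oxanorbornene alkene, is indifferent to sulfur (which would poison a palladium catalyst) and to the ketone, and makes cycloreversion impossible.

Step 8
Reactants: 12 dihydro cycloadduct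
Product: 14 (3R,4R,5R,9S,10S)-3,10-epoxy tricycle with C6 methylene, C8 spiro-1,3-dithiane and 9-triisopropylsilyloxy group, via N-silyl hydrazone 13 (not isolated)
Conditions: t-BuMe2SiNH–NHSiMe2t-Bu, Sc(OTf)3 (1 mol %), neat, 100 °C; then KOt-Bu, t-BuOH, DMSO, 23 to 60 °C
Reagents that add atoms: none
Why: Wolff–Kishner reduction through the N-silyl hydrazone, which forms under Sc(OTf)3 catalysis even at a ketone next to a quaternary carbon and loses dinitrogen under tert-butoxide at moderate temperature, removes the C6 carbonyl that was needed only to activate the dienophile, while the hindered silyl ether, the dithiane and the oxygen bridge should tolerate the base.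

Step 9
Reactants: 14 deoxygenated dithiane
Product: 15 (3R,4R,5R,9S,10S)-3,10-epoxy-4,5-dimethyl-9-(triisopropylsilyloxy)decalin-8-one (tricyclic ketone)
Conditions: PhI(OCOCF3)2, MeCN/H2O 9:1, 0 °C
Reagents that add atoms: water, O
Why: Oxidative hydrolysis of the dithioacetal with the hypervalent iodine reagent in aqueous acetonitrile unmasks the C8 ketone under conditions that leave the silyl ether and the ether bridge alone.

Step 10
Reactants: 15 tricyclic ketone; 16 acetone
Product: 18 7-(2-hydroxypropan-2-yl) derivative of 15 (tertiary aldol; C7 configuration not controlled), via lithium C7–C8 enolate 17 (not isolated)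
Conditions: LiN(i-Pr)2, THF, −78 °C; acetone, −78 °C; AcOH quench at −78 °C
Reagents that add atoms: none
Why: Kinetic deprotonation with the lithium amide occurs at the C7 methylene (the C9 hydrogen is shielded by the silyloxy group and the bridgehead) and the enolate adds to acetone in a crossed aldol reaction; the new C7 centre is of no consequence because it becomes sp2 in step 11.

Step 11
Reactants: 18 tertiary aldol
Product: 21 (3R,4R,5R)-3-hydroxy-4,5-dimethyl-7-(propan-2-ylidene)-9-(triisopropylsilyloxy)-Δ9(10)-octalin-8-one, via tertiary mesylate 19 (not isolated), via isopropylidene tricyclic ketone 20 (not isolated)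
Conditions: MsCl (1.1 equiv), Et3N, CH2Cl2, 0 °C to rt; then DBU, 40 °C
Reagents that add atoms: none
Why: Mesylation of the tertiary aldol and E1cB loss of mesylate give the conjugated isopropylidene ketone, and the amidine base then removes the axial C9 hydrogen, which is antiperiplanar to the C10–O bond, so that a second E1cB elimination opens the strained oxygen bridge to the C9=C10 silyl enol ether and frees the C3 hydroxyl with its configuration unchanged.

Step 12
Reactants: 22 3-methylfuran-2(5H)-one
Product: 24 4-methoxybenzyl (Z)-4-hydroxy-2-methylbut-2-enoate, via potassium (Z)-4-hydroxy-2-methylbut-2-enoate 23 (not isolated)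
Conditions: KOH (1.0 equiv), MeOH/H2O, 0 °C to rt; concentrate; 4-methoxybenzyl chloride, DMF, rt
Reagents that add atoms: potassium hydroxide, [K+].[OH-]; 4-methoxybenzyl chloride, COc1ccc(CCl)cc1
Why: Saponification of the butenolide keeps the Z geometry that the ring enforces, and O-alkylation of the potassium carboxylate with the benzylic chloride gives the ester while the neutral primary alcohol is not alkylated.

Step 13
Reactants: 24 4-methoxybenzyl (Z)-4-hydroxy-2-methylbut-2-enoate; 25 angelic acid, (Z)-2-methylbut-2-enoic acid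
Product: 27 4-methoxybenzyl (Z)-2-methyl-4-[(Z)-2-methylbut-2-enoyloxy]but-2-enoate, via angelic 2,4,6-trichlorobenzoic anhydride 26 (not isolated)
Conditions: 25, 2,4,6-trichlorobenzoyl chloride, Et3N, toluene, rt; then 24, 50 °C (no DMAP)
Reagents that add atoms: none
Why: Yamaguchi-type esterification through the mixed anhydride, run without nucleophilic catalyst to avoid Z to E isomerisation of the angelate, should acylate the primary allylic alcohol faster than it can lactonise.

Step 14
Reactants: 27 4-methoxybenzyl diester
Product: 28 (Z)-2-methyl-4-[(Z)-2-methylbut-2-enoyloxy]but-2-enoic acid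
Conditions: CF3CO2H, anisole, CH2Cl2, 0 °C
Reagents that add atoms: none
Why: Acidolysis of the 4-methoxybenzyl ester with scavenging of the benzyl cation by anisole frees the acid without touching the allylic ester or the Z double bonds.

Step 15
Reactants: 21 hydroxy dienone silyl enol ether; 28 side-chain acid
Product: 30 9-O-triisopropylsilyl ether of the target, via side-chain 2,4,6-trichlorobenzoic anhydride 29 (not isolated)
Conditions: 28, 2,4,6-trichlorobenzoyl chloride, Et3N, toluene, rt; then 21, 80 °C (no DMAP)
Reagents that add atoms: none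
Why: Yamaguchi esterification of the secondary C3 alcohol through the mixed anhydride, again without nucleophilic catalyst, attaches the side chain with retention at C3 (the C–O bond of the alcohol is not broken) while the enol oxygen is blocked as its silyl ether.

Step 16
Reactants: 30 silyl-protected ester
Product: 31 target, CNP0301409.1
Conditions: HF·pyridine, pyridine, THF, 0 °C
Reagents that add atoms: none
Why: Fluoride cleaves the silyl enol ether, which is far more labile than the esters, and the liberated enol stays as the hydrogen-bonded diosphenol tautomer of the 1,2-diketone.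

Compound list
1 | furfural | O=Cc1ccco1 | starting material
2 | ethynylmagnesium bromide | C#C[Mg]Br | starting material
3 | bromomagnesium 1-(furan-2-yl)prop-2-yn-1-olate | C#CC(O[Mg]Br)c1ccco1 | intermediate
4 | rac-1-(furan-2-yl)prop-2-yn-1-yl acetate | CC(=O)OC(C#C)c1ccco1 | intermediate
5 | (R)-1-(furan-2-yl)prop-2-yn-1-ol | O[C@H](C#C)c1ccco1 | intermediate
6 | (R)-2-[1-(triisopropylsilyloxy)prop-2-yn-1-yl]furan | CC(C)[Si](C(C)C)(C(C)C)O[C@H](C#C)c1ccco1 | intermediate
7 | tigloyl chloride, (E)-2-methylbut-2-enoyl chloride | C/C=C(\C)C(=O)Cl | starting material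
8 | (R,E)-1-(furan-2-yl)-5-methyl-1-(triisopropylsilyloxy)hept-5-en-2-yn-4-one | CC(C)[Si](C(C)C)(C(C)C)O[C@H](C#CC(=O)/C(C)=C/C)c1ccco1 | intermediate
9 | mono-thiol adduct: (S)-1-(furan-2-yl)-5-methyl-2-(3-sulfanylpropylsulfanyl)-1-(triisopropylsilyloxy)hepta-2,5-dien-4-one | CC(C)[Si](C(C)C)(C(C)C)O[C@H](C(SCCCS)=CC(=O)/C(C)=C/C)c1ccco1 | intermediate
10 | (S,E)-1-{2-[(furan-2-yl)(triisopropylsilyloxy)methyl]-1,3-dithian-2-yl}-3-methylpent-3-en-2-one | CC(C)[Si](C(C)C)(C(C)C)O[C@H](C1(CC(=O)/C(C)=C/C)SCCCS1)c1ccco1 | intermediate
11 | (3R,4R,5R,9S,10S) cycloadduct: 3,10-epoxy bridge, C1=C2, C6 ketone, C8 spiro-1,3-dithiane, 9-OSi(i-Pr)3 | C[C@H]1[C@H]2C=C[C@@]3(O2)[C@H](O[Si](C(C)C)(C(C)C)C(C)C)C4(SCCCS4)CC(=O)[C@]13C | intermediate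
12 | (3R,4R,5R,9S,10S) 1,2-dihydro cycloadduct | C[C@H]1[C@H]2CC[C@@]3(O2)[C@H](O[Si](C(C)C)(C(C)C)C(C)C)C4(SCCCS4)CC(=O)[C@]13C | intermediate
13 | N-(tert-butyldimethylsilyl) hydrazone of 12 | C[C@H]1[C@H]2CC[C@@]3(O2)[C@H](O[Si](C(C)C)(C(C)C)C(C)C)C4(SCCCS4)CC(=NN[Si](C)(C)C(C)(C)C)[C@]13C | intermediate
14 | (3R,4R,5R,9S,10S) 6-deoxo tricycle with C8 spiro-1,3-dithiane | C[C@H]1[C@H]2CC[C@@]3(O2)[C@H](O[Si](C(C)C)(C(C)C)C(C)C)C4(SCCCS4)CC[C@]13C | intermediate
15 | (3R,4R,5R,9S,10S)-3,10-epoxy-4,5-dimethyl-9-(triisopropylsilyloxy)decalin-8-one | C[C@H]1[C@H]2CC[C@@]3(O2)[C@H](O[Si](C(C)C)(C(C)C)C(C)C)C(=O)CC[C@]13C | intermediate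
16 | acetone | CC(C)=O | starting material
17 | lithium C7–C8 enolate of 15 | C[C@H]1[C@H]2CC[C@@]3(O2)[C@H](O[Si](C(C)C)(C(C)C)C(C)C)C(O[Li])=CC[C@]13C | intermediate
18 | 7-(2-hydroxypropan-2-yl) derivative of 15 (C7 epimers) | C[C@H]1[C@H]2CC[C@@]3(O2)[C@H](O[Si](C(C)C)(C(C)C)C(C)C)C(=O)C(C(C)(C)O)C[C@]13C | intermediate
19 | methanesulfonate of 18 | C[C@H]1[C@H]2CC[C@@]3(O2)[C@H](O[Si](C(C)C)(C(C)C)C(C)C)C(=O)C(C(C)(C)OS(C)(=O)=O)C[C@]13C | intermediate
20 | 7-(propan-2-ylidene) derivative of 15 | C[C@H]1[C@H]2CC[C@@]3(O2)[C@H](O[Si](C(C)C)(C(C)C)C(C)C)C(=O)C(=C(C)C)C[C@]13C | intermediate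
21 | (3R,4R,5R)-3-hydroxy-4,5-dimethyl-7-(propan-2-ylidene)-9-(triisopropylsilyloxy)-Δ9(10)-octalin-8-one | O[C@@H]1CCC2=C(O[Si](C(C)C)(C(C)C)C(C)C)C(=O)C(=C(C)C)C[C@]2(C)[C@H]1C | intermediate
22 | 3-methylfuran-2(5H)-one | CC1=CCOC1=O | starting material
23 | potassium (Z)-4-hydroxy-2-methylbut-2-enoate | OC/C=C(/C)C(=O)[O-].[K+] | intermediate
24 | 4-methoxybenzyl (Z)-4-hydroxy-2-methylbut-2-enoate | OC/C=C(/C)C(=O)OCc1ccc(OC)cc1 | intermediate
25 | angelic acid, (Z)-2-methylbut-2-enoic acid | C/C=C(/C)C(=O)O | starting material
26 | angelic 2,4,6-trichlorobenzoic anhydride | C/C=C(/C)C(=O)OC(=O)c1c(Cl)cc(Cl)cc1Cl | intermediate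
27 | 4-methoxybenzyl (Z)-2-methyl-4-[(Z)-2-methylbut-2-enoyloxy]but-2-enoate | C/C=C(/C)C(=O)OC/C=C(/C)C(=O)OCc1ccc(OC)cc1 | intermediate
28 | (Z)-2-methyl-4-[(Z)-2-methylbut-2-enoyloxy]but-2-enoic acid | C/C=C(/C)C(=O)OC/C=C(/C)C(=O)O | intermediate
29 | mixed anhydride of 28 with 2,4,6-trichlorobenzoic acid | C/C=C(/C)C(=O)OC/C=C(/C)C(=O)OC(=O)c1c(Cl)cc(Cl)cc1Cl | intermediate
30 | 9-O-triisopropylsilyl ether of the target | C/C=C(/C)C(=O)OC/C=C(/C)C(=O)O[C@@H]1CCC2=C(O[Si](C(C)C)(C(C)C)C(C)C)C(=O)C(=C(C)C)C[C@]2(C)[C@H]1C | intermediate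
31 | CNP0301409.1, (3R,4R,5R)-9-hydroxy-4,5-dimethyl-8-oxo-7-(propan-2-ylidene)-Δ9(10)-octalin-3-yl (Z)-2-methyl-4-[(Z)-2-methylbut-2-enoyloxy]but-2-enoate | C/C=C(/C)C(=O)OC/C=C(/C)C(=O)O[C@@H]1CCC2=C(O)C(=O)C(=C(C)C)C[C@]2(C)[C@H]1C | target

Total step count: 16. Longest linear sequence: 13 steps (steps 1 to 11, then 15 and 16); steps 12 to 14 make the side-chain acid in parallel.

Steps most likely to fail

Step 6. The cycloaddition may stop at an unfavourable equilibrium or revert, because the dienophile is a trisubstituted enone. The Lewis acid may also ionise the furylic C–O bond, and facial selectivity may be poor. If the facial sense is opposite to the model, the (S)-acetate left from step 2 is carried forward instead. The fallback uses the known acceleration of furan cycloadditions by a halogen on the furan and sets out from 6. N-Bromosuccinimide in DMF at 0 °C should brominate the free furan α-position to give the 5-bromofuryl alkyne F1. Deprotonation of the alkyne with EtMgBr and acylation with N-methoxy-N-methyl-(E)-2-methylbut-2-enamide should give the bromo ynone F2, and dithiol addition as in step 5 the bromo keto dithiane F3. Heating in toluene at 80 °C should give the 3-bromo cycloadduct F4, and diimide reduction as in step 7 the dihydro bromide F5. Radical debromination of the bridgehead bromide with Bu3SnH and azobisisobutyronitrile returns to the route at 12.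

Step 8. Hydrazone formation may be slow at the ketone next to the quaternary carbon, and the strong base may open the β-keto dithiane by retro-Michael elimination or strip the silyl ether. The fallback is a neutral radical deoxygenation and sets out from 12. NaBH4 in MeOH should reduce the ketone to the C6 alcohol F6, and NaH, CS2 and MeI should give the S-methyl xanthate F7. Barton–McCombie reduction with Bu3SnH and azobisisobutyronitrile in toluene at 110 °C returns to the route at 14.

Step 15. Acylation of the secondary alcohol may be slow, and the two Z-2-methylbut-2-enoyl units may isomerise to the E forms under the activation conditions. The fallback builds the central double bond on the core instead and sets out from 21 and 25. Coupling of 21 with 2-[bis(2,2,2-trifluoroethoxy)phosphoryl]propanoic acid (dicyclohexylcarbodiimide, DMAP, CH2Cl2) should give the phosphonate ester F8. Angelic acid 25 is alkylated as its potassium salt with allyl bromide to allyl angelate F9, whose terminal alkene is cleaved with OsO4 (catalytic) and NaIO4 to 2-oxoethyl angelate F10. Z-selective Still–Gennari olefination of F10 with F8 (KN(SiMe3)2, 18-crown-6, THF, −78 °C) returns to the route at 30 and makes steps 12 to 14 unnecessary.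

Further compounds
F1 | step 6 | (R)-2-bromo-5-[1-(triisopropylsilyloxy)prop-2-yn-1-yl]furan | CC(C)[Si](C(C)C)(C(C)C)O[C@H](C#C)c1ccc(Br)o1
F2 | step 6 | 5-bromofuryl analogue of ynone 8 | CC(C)[Si](C(C)C)(C(C)C)O[C@H](C#CC(=O)/C(C)=C/C)c1ccc(Br)o1
F3 | step 6 | 5-bromofuryl analogue of keto dithiane 10 | CC(C)[Si](C(C)C)(C(C)C)O[C@H](C1(CC(=O)/C(C)=C/C)SCCCS1)c1ccc(Br)o1
F4 | step 6 | 3-bromo analogue of cycloadduct 11 | C[C@H]1[C@@]2(Br)C=C[C@@]3(O2)[C@H](O[Si](C(C)C)(C(C)C)C(C)C)C4(SCCCS4)CC(=O)[C@]13C
F5 | step 6 | 3-bromo analogue of dihydro cycloadduct 12 | C[C@H]1[C@@]2(Br)CC[C@@]3(O2)[C@H](O[Si](C(C)C)(C(C)C)C(C)C)C4(SCCCS4)CC(=O)[C@]13C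
F6 | step 8 | C6 alcohol from 12 (C6 epimers) | C[C@H]1[C@H]2CC[C@@]3(O2)[C@H](O[Si](C(C)C)(C(C)C)C(C)C)C4(SCCCS4)CC(O)[C@]13C
F7 | step 8 | S-methyl xanthate of F6 | C[C@H]1[C@H]2CC[C@@]3(O2)[C@H](O[Si](C(C)C)(C(C)C)C(C)C)C4(SCCCS4)CC(OC(=S)SC)[C@]13C
F8 | step 15 | 2-[bis(2,2,2-trifluoroethoxy)phosphoryl]propanoate of 21 | CC(C(=O)O[C@@H]1CCC2=C(O[Si](C(C)C)(C(C)C)C(C)C)C(=O)C(=C(C)C)C[C@]2(C)[C@H]1C)P(=O)(OCC(F)(F)F)OCC(F)(F)F
F9 | step 15 | allyl (Z)-2-methylbut-2-enoate | C/C=C(/C)C(=O)OCC=C
F10 | step 15 | 2-oxoethyl (Z)-2-methylbut-2-enoate | C/C=C(/C)C(=O)OCC=O
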